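## Retrosynthetic overview

1. The γ-lactone is closed last, by oxidative lactonisation of the C6-OH/C12-OH 2-methylene-1,4-diol 36. Before that come C14 acetylation, Katsuki–Sharpless epoxidation of the C14 allylic alcohol (C1–C10 oxirane), and Yamaguchi acylation of 8β-OH with (2R,3R)-epoxyangelic acid 9.
2. The ten-membered carbocycle comes from an eight-membered one. Ynoate 4 (C9, C10, C14) adds [2+2] to silyl enol ether 25 (C8=C1), and the C1–C8 bond of the resulting bicyclo[6.2.0]decadiene then opens conrotatorily with release of strain.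
3. Enabling feature: the array C8(O)–C9H2–C10(C14H2O)=C1 is, at the enol level, a 1-oxy-1,3-diene (C8=C9–C10=C1). That diene is the opened form of a 3-oxycyclobutene whose C1–C8 bond is shared with an eight-membered ring C1–C8. This small ring holds the cis C4=C5 alkene easily, while the trans C1=C10 unit (later the trans-oxirane) appears only on ring opening.
4. Cyclooctenone 23 comes from ring-closing metathesis (C4=C5), Weinreb ketone synthesis (C8–C1), SeO2 hydroxylation (C12), and an Evans syn aldol (C6–C7) of a senecioyl imide with acrolein.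
5. Order of rings: eight-membered ring, transient cyclobutene, ten-membered ring, C1–C10 oxirane, γ-lactone. The side-chain oxirane arrives with acid 9.

Key step: step 14

Remark: germacrane numbering of the target (ring C1–C10, lactone C11/C12, methylene C13, acetoxymethyl C14, methyl C15) is used for all ring intermediates. The ring-trans C1=C10 alkene is CIP-Z because of its CH2O group. Compounds 5 and 20 are taken as commercial.

## Route

Step 1
Reactants: 1 prop-2-yn-1-ol
Product: 2 triethyl(prop-2-yn-1-yloxy)silane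
Conditions: Et3SiCl, imidazole, CH2Cl2, 0 to 23 °C
Reagents that add atoms: chlorotriethylsilane, CC[Si](Cl)(CC)CC
Why: Imidazole-assisted silylation of a primary alcohol, with TES chosen because it can later be removed beside TBS ethers.

Step 2
Reactants: 2 triethyl(prop-2-yn-1-yloxy)silane
Product: 4 allyl 4-(triethylsilyloxy)but-2-ynoate, via lithium acetylide 3 (not isolated)
Conditions: n-BuLi, THF, −78 °C; ClCO2CH2CH=CH2, −78 to 0 °C
Reagents that add atoms: allyl chloroformate, C=CCOC(=O)Cl
Why: Deprotonation of the terminal alkyne and C-acylation of the acetylide with a chloroformate is the standard ynoate synthesis, and the allyl ester allows neutral removal later.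

Step 3
Reactants: 5 methyl (Z)-2-methylbut-2-enoate (methyl angelate)
Product: 6 (Z)-2-methylbut-2-en-1-ol
Conditions: iBu2AlH, CH2Cl2, −78 °C; aq. Rochelle salt
Reagents that add atoms: none
Why: 1,2-Reduction of the enoate at low temperature should give the allylic alcohol without Z to E isomerisation.

Step 4
Reactants: 6 (Z)-2-methylbut-2-en-1-ol
Product: 7 [(2S,3R)-2,3-dimethyloxiran-2-yl]methanol
Conditions: Ti(OiPr)4 (10 mol %), L-(+)-diethyl tartrate (12 mol %), t-BuOOH, 4 Å MS, CH2Cl2, −20 °C
Reagents that add atoms: tert-butyl hydroperoxide, CC(C)(C)OO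
Why: Katsuki–Sharpless asymmetric epoxidation, in which L-(+)-tartrate selects the face leading to (2S,3R) and syn oxygen transfer keeps the angelate (Z) relationship of the substituents.

Step 5
Reactants: 7 [(2S,3R)-2,3-dimethyloxiran-2-yl]methanol
Product: 9 (2R,3R)-2,3-dimethyloxirane-2-carboxylic acid (epoxyangelic acid), via epoxy aldehyde 8 (not isolated)
Conditions: TEMPO (cat.), PhI(OAc)2, MeCN/H2O, 23 °C
Reagents that add atoms: water, O
Why: Oxoammonium oxidation in aqueous medium takes the primary alcohol through the aldehyde hydrate to the acid without touching the oxirane or its two stereocentres (the descriptor at C2 changes only by CIP priority).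

Step 6
Reactants: 10 (S)-4-benzyl-1,3-oxazolidin-2-one; 11 3-methylbut-2-enoyl chloride
Product: 13 (S)-4-benzyl-3-(3-methylbut-2-enoyl)-1,3-oxazolidin-2-one, via N-lithio oxazolidinone 12 (not isolated)
Conditions: n-BuLi, THF, −78 °C; then 11, −78 to 0 °C
Reagents that add atoms: none
Why: N-Acylation of the lithiated auxiliary is the standard entry to Evans imides and avoids the vinylketene formation that an amine base would cause.

Step 7
Reactants: 13 senecioyl imide; 14 acrolein
Product: 16 (S)-4-benzyl-3-[(2S,3R)-3-hydroxy-2-(prop-1-en-2-yl)pent-4-enoyl]-1,3-oxazolidin-2-one, via boron dienolate 15 (not isolated)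
Conditions: Bu2BOTf, Et3N, CH2Cl2, −78 to 0 °C; 14, −78 °C; then pH 7 buffer, MeOH, H2O2, 0 °C
Reagents that add atoms: none
Why: Evans boron aldol reaction, in which soft γ-deprotonation gives the (Z)-O-boron dienolate; this reacts at its α-carbon through a Zimmerman–Traxler chair on the face away from the benzyl group, setting C6 (R) and C7 (S here) in the syn relationship that later becomes the trans lactone fusion.

Step 8
Reactants: 16 aldol adduct
Product: 17 (2S,3R)-3-hydroxy-N-methoxy-N-methyl-2-(prop-1-en-2-yl)pent-4-enamide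
Conditions: MeONHMe·HCl, AlMe3, CH2Cl2, −10 to 0 °C; aq. Rochelle salt
Reagents that add atoms: N,O-dimethylhydroxylamine hydrochloride, CNOC.Cl
Why: Aluminium amide transamidation (Weinreb amide formation), helped by the free C6 hydroxyl through an aluminium alkoxide, releases the auxiliary without touching C6 or C7.

Step 9
Reactants: 17 Weinreb amide
Product: 18 (2S,3R)-3-hydroxy-2-(3-hydroxyprop-1-en-2-yl)-N-methoxy-N-methylpent-4-enamide
Conditions: SeO2 (30 mol %), t-BuOOH, CH2Cl2, 0 to 23 °C
Reagents that add atoms: tert-butyl hydroperoxide, CC(C)(C)OO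
Why: SeO2 allylic hydroxylation (ene reaction, then [2,3]-sigmatropic shift) attacks the more nucleophilic 1,1-disubstituted alkene and oxidises its CH3 (C12) in preference to the tertiary C7–H, the monosubstituted vinyl group being far less reactive.

Step 10
Reactants: 18 diol
Product: 19 bis-TBS ether of 18 (C6-OTBS, C12-OTBS)
Conditions: TBSOTf, 2,6-lutidine, CH2Cl2, 0 °C
Reagents that add atoms: tert-butyldimethylsilyl triflate, CC(C)(C)[Si](C)(C)OS(=O)(=O)C(F)(F)F
Why: Silyl triflate with a hindered pyridine base silylates both the primary and the hindered secondary allylic hydroxyl without epimerisation, and both groups can later be removed in one step.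

Step 11
Reactants: 20 5-bromo-2-methylpent-1-ene; 19 bis-TBS Weinreb amide
Product: 22 (3R,4S)-3-(TBSO)-4-[3-(TBSO)prop-1-en-2-yl]-9-methyldeca-1,9-dien-5-one, via Grignard reagent 21 (not isolated)
Conditions: Mg, THF, 40 °C; then 19, THF, 0 °C; aq. NH4Cl
Reagents that add atoms: none
Why: Weinreb ketone synthesis, in which the magnesium-chelated tetrahedral adduct survives until work-up, so that a single addition delivers C1–C4 and C15 without epimerising C7.

Step 12
Reactants: 22 trienone
Product: 23 (2S,3R,4Z)-3-(TBSO)-2-[3-(TBSO)prop-1-en-2-yl]-5-methylcyclooct-4-en-1-one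
Conditions: second-generation Grubbs catalyst (H2IMes)(PCy3)Cl2Ru=CHPh (10 mol %), toluene (1 mM), 80 °C
Reagents that add atoms: none
Why: Ring-closing metathesis initiates at the C5 vinyl group and closes on the 1,1-disubstituted C4 alkene (C11=C13 could only give a cyclobutene or a tetrasubstituted alkene), and the eight-membered ring enforces the cis ring geometry that is the 4Z alkene of the target.

Step 13
Reactants: 23 cyclooctenone
Product: 25 C8=C1 tert-butyldimethylsilyl enol ether of 23, via lithium enolate 24 (not isolated)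
Conditions: LiN(iPr)2, THF, −78 °C; TBSOTf, −78 °C; Et3N, aq. NaHCO3
Reagents that add atoms: tert-butyldimethylsilyl triflate, CC(C)(C)[Si](C)(C)OS(=O)(=O)C(F)(F)F
Why: Kinetic deprotonation by the bulky amide takes the unhindered C1 methylene and not the tertiary, flanked C7–H, and O-silylation fixes the necessarily ring-cis C8=C1 enolate as a robust silyl enol ether.

Step 14
Reactants: 25 silyl enol ether; 4 allyl 4-(triethylsilyloxy)but-2-ynoate
Product: 27 ring-expanded ten-membered silyl dienol ether allyl ester, via cis-fused siloxycyclobutene 26 (not isolated)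
Conditions: 4 (1.5 equiv), HNTf2 (5 mol %), CH2Cl2, −78 to −20 °C; Et3N; solvent change to toluene, 80 °C
Reagents that add atoms: none
Why: HNTf2 is silylated in situ to TBSNTf2, which activates ynoate 4 for Mukaiyama–Michael attack by C1 of the only electron-rich alkene (the vinylidene, trisubstituted and allyl alkenes stay inert), and the silyl allenolate then closes on the siloxycarbenium carbon C8 (4-exo-trig) to the cis-fused cyclobutene 26, the known acid-catalysed [2+2] cycloaddition of silyl enol ethers with acetylenic esters. On warming, 26 releases about 30 kcal/mol of cyclobutene strain by thermal conrotatory 4π electrocyclic opening of C1–C8, the only sp3–sp3 bond of the four-membered ring and the bond shared with the eight-membered ring, so that C9 and C10 are inserted and the ten-membered ring arises by bond cleavage and not by cyclisation, as in the classical two-carbon enlargement of cyclic enol ether or enamine adducts of acetylenic esters. Regiochemistry follows polarity: nucleophilic C1 bonds to the β-carbon of 4 (C10, carrying C14) and the ester-bearing carbon becomes C9. The cis fusion forces conrotation to give one cis and one trans ring alkene, and torquoselectivity decides which, because the siloxy donor on C8 and the alkyl chain C2 on C1 both rotate outward while C7 and H1 rotate inward, making C8=C9 ring-cis and C1=C10 ring-trans. No lasting stereocentre is created: C1 and C8 of 26 are erased, so both cis-fused diastereomers of 26 converge on 27, and C6 and C7 are untouched. The push–pull substitution (O-donor on C8, ester on C9) lowers the barrier so that 80 °C should suffice, below the range of Cope or [1,5]-hydrogen shifts of the product.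

Step 15
Reactants: 27 silyl dienol ether allyl ester
Product: 29 ten-membered ketone (C8=O, C9H2, ring-trans C1=C10 bearing CH2OTES), via beta-keto acid 28 (not isolated)
Conditions: Pd(PPh3)4 (5 mol %), morpholine, THF, 23 °C; then pH 6 phosphate buffer, 35 °C
Reagents that add atoms: none
Why: Tsuji–Trost deallylation by zerovalent palladium with morpholine as allyl acceptor frees the carboxylate, the vinylogous silyl ester at C8 hydrolyses in the buffer, and the β-keto acid loses CO2 through the usual six-membered transition state, kinetic α-protonation of the dienol at C9 leaving C1=C10 unconjugated and ring-trans.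

Step 16
Reactants: 29 ketone
Product: 30 (8R)-alcohol (8β-OH)
Conditions: (S)-2-methyl-CBS-oxazaborolidine, catecholborane, toluene, −78 °C
Reagents that add atoms: none
Why: Corey–Bakshi–Shibata reduction, in which the branched C7 side acts as the large and the C9 methylene as the small substituent, so that the (S)-oxazaborolidine should give the (8R) alcohol (anti to C6-O), and catecholborane at low temperature leaves the alkenes unhydroborated.

Step 17
Reactants: 30 8β-alcohol; 9 epoxyangelic acid
Product: 32 8β-[(2R,3R)-epoxyangelate] ester, via mixed anhydride 31 (not isolated)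
Conditions: 9, 2,4,6-Cl3C6H2COCl, Et3N, toluene, 23 °C; then 30, DMAP
Reagents that add atoms: none
Why: Yamaguchi esterification through the mixed anhydride and its acylpyridinium ion acylates the hindered alcohol with retention at C8, and the acid has no α-hydrogen, so its stereocentres cannot epimerise.

Step 18
Reactants: 32 ester
Product: 33 C14 allylic alcohol
Conditions: PPTS (cat.), MeOH/CH2Cl2, 0 °C
Reagents that add atoms: none
Why: Acid-catalysed methanolysis discriminates by bulk at silicon, so that the primary TES ether is cleaved much faster than the TBS ethers, and the electron-poor glycidic ester tolerates the weak acid.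

Step 19
Reactants: 33 allylic alcohol
Product: 34 (1R,10S)-1,10-epoxy-14-ol
Conditions: Ti(OiPr)4 (20 mol %), L-(+)-diethyl tartrate (24 mol %), t-BuOOH, 4 Å MS, CH2Cl2, −20 °C
Reagents that add atoms: tert-butyl hydroperoxide, CC(C)(C)OO
Why: Katsuki–Sharpless asymmetric epoxidation, in which titanium-bound C14-OH directs oxygen to C1=C10 only (C4=C5 and C11=C13 carry no free allylic OH), L-(+)-tartrate selects the face giving (1R,10S), and syn transfer turns the ring-trans alkene into the trans-oxirane.

Step 20
Reactants: 34 epoxy alcohol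
Product: 35 C14 acetate
Conditions: Ac2O, pyridine, DMAP (cat.), CH2Cl2, 0 °C
Reagents that add atoms: acetic anhydride, CC(=O)OC(C)=O
Why: Standard O-acetylation of the primary epoxy alcohol under mildly basic conditions that open neither oxirane and that block any Payne shift once the oxygen is acylated.

Step 21
Reactants: 35 acetate
Product: 36 C6,C12-diol
Conditions: Et3N·3HF, MeCN, 23 °C
Reagents that add atoms: none
Why: Fluoride-driven Si–O cleavage by the nearly neutral amine–HF complex removes both TBS groups without acid-induced transannular opening of the C1–C10 oxirane or base-induced acyl migration.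

Step 22
Reactants: 36 diol
Product: 38 target CNP0232260.3, via lactol 37 (not isolated)
Conditions: TEMPO (cat.), PhI(OAc)2, CH2Cl2, 23 °C
Reagents that add atoms: none
Why: TEMPO/PhI(OAc)2 oxidises the primary allylic C12-OH selectively to the enal, C6-OH closes the lactol (5-exo-trig) and a second oxidation gives the α-methylene-γ-lactone, whose trans fusion follows from the C6/C7 configuration set in step 7.

## Compound list

1 | prop-2-yn-1-ol | C#CCO | starting material
2 | triethyl(prop-2-yn-1-yloxy)silane | C#CCO[Si](CC)(CC)CC | intermediate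
3 | lithium acetylide of 2 | [Li]C#CCO[Si](CC)(CC)CC | intermediate
4 | allyl 4-(triethylsilyloxy)but-2-ynoate | C=CCOC(=O)C#CCO[Si](CC)(CC)CC | intermediate
5 | methyl (Z)-2-methylbut-2-enoate | C/C=C(/C)C(=O)OC | starting material
6 | (Z)-2-methylbut-2-en-1-ol | C/C=C(/C)CO | intermediate
7 | [(2S,3R)-2,3-dimethyloxiran-2-yl]methanol | OC[C@]1(C)O[C@@H]1C | intermediate
8 | (2R,3R)-2,3-dimethyloxirane-2-carbaldehyde | O=C[C@]1(C)O[C@@H]1C | intermediate
9 | (2R,3R)-2,3-dimethyloxirane-2-carboxylic acid | OC(=O)[C@]1(C)O[C@@H]1C | intermediate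
10 | (S)-4-benzyl-1,3-oxazolidin-2-one | O=C1N[C@@H](Cc2ccccc2)CO1 | starting material
11 | 3-methylbut-2-enoyl chloride | CC(C)=CC(=O)Cl | starting material
12 | N-lithio-(S)-4-benzyloxazolidin-2-one | [Li]N1[C@@H](Cc2ccccc2)COC1=O | intermediate
13 | (S)-4-benzyl-3-(3-methylbut-2-enoyl)oxazolidin-2-one | CC(C)=CC(=O)N1[C@@H](Cc2ccccc2)COC1=O | intermediate
14 | acrolein | C=CC=O | starting material
15 | (Z)-O-dibutylboron dienolate of 13 | C=C(C)/C=C(\OB(CCCC)CCCC)N1[C@@H](Cc2ccccc2)COC1=O | intermediate
16 | Evans syn aldol adduct, (2S,3R) in the acyl chain (C7 S, C6 R) | C=C[C@@H](O)[C@H](C(C)=C)C(=O)N1[C@@H](Cc2ccccc2)COC1=O | intermediate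
17 | (2S,3R)-3-hydroxy-N-methoxy-N-methyl-2-(prop-1-en-2-yl)pent-4-enamide | C=C[C@@H](O)[C@H](C(C)=C)C(=O)N(C)OC | intermediate
18 | (2S,3R)-3-hydroxy-2-(3-hydroxyprop-1-en-2-yl)-N-methoxy-N-methylpent-4-enamide | C=C[C@@H](O)[C@H](C(=C)CO)C(=O)N(C)OC | intermediate
19 | bis-TBS ether of 18 | C=C[C@@H](O[Si](C)(C)C(C)(C)C)[C@H](C(=C)CO[Si](C)(C)C(C)(C)C)C(=O)N(C)OC | intermediate
20 | 5-bromo-2-methylpent-1-ene | C=C(C)CCCBr | starting material
21 | 4-methylpent-4-enylmagnesium bromide | C=C(C)CCC[Mg]Br | intermediate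
22 | (3R,4S)-3-(TBSO)-4-[3-(TBSO)prop-1-en-2-yl]-9-methyldeca-1,9-dien-5-one | C=C[C@@H](O[Si](C)(C)C(C)(C)C)[C@H](C(=C)CO[Si](C)(C)C(C)(C)C)C(=O)CCCC(C)=C | intermediate
23 | (2S,3R,4Z)-3-(TBSO)-2-[3-(TBSO)prop-1-en-2-yl]-5-methylcyclooct-4-en-1-one | C/C1=C/[C@@H](O[Si](C)(C)C(C)(C)C)[C@H](C(=C)CO[Si](C)(C)C(C)(C)C)C(=O)CCC1 | intermediate
24 | kinetic C8=C1 lithium enolate of 23 | C/C1=C/[C@@H](O[Si](C)(C)C(C)(C)C)[C@H](C(=C)CO[Si](C)(C)C(C)(C)C)/C(O[Li])=C\CC1 | intermediate
25 | C8=C1 TBS enol ether of 23 (both ring alkenes cis; C6, C7 unchanged) | C/C1=C/[C@@H](O[Si](C)(C)C(C)(C)C)[C@H](C(=C)CO[Si](C)(C)C(C)(C)C)/C(O[Si](C)(C)C(C)(C)C)=C\CC1 | intermediate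
26 | cis-fused bicyclo[6.2.0]deca-4,9-diene: C8 OTBS, C9 CO2allyl, C10 CH2OTES, C1 H (one of two cis-fused diastereomers drawn; both give 27) | C/C1=C/[C@@H](O[Si](C)(C)C(C)(C)C)[C@H](C(=C)CO[Si](C)(C)C(C)(C)C)[C@@]2(O[Si](C)(C)C(C)(C)C)C(C(=O)OCC=C)=C(CO[Si](CC)(CC)CC)[C@H]2CC1 | intermediate
27 | ten-membered silyl dienol ether: C8(OTBS)=C9(CO2allyl) ring-cis, C10(CH2OTES)=C1 ring-trans, C4=C5 ring-cis | C/C1=C/[C@@H](O[Si](C)(C)C(C)(C)C)[C@H](C(=C)CO[Si](C)(C)C(C)(C)C)/C(O[Si](C)(C)C(C)(C)C)=C(C(=O)OCC=C)\C(CO[Si](CC)(CC)CC)=C\CC1 | intermediate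
28 | β-keto acid (C8=O, C9 CO2H, epimers at C9) | C/C1=C/[C@@H](O[Si](C)(C)C(C)(C)C)[C@H](C(=C)CO[Si](C)(C)C(C)(C)C)C(=O)C(C(=O)O)/C(CO[Si](CC)(CC)CC)=C/CC1 | intermediate
29 | (2S,3R,4Z,8Z)-3-(TBSO)-2-[3-(TBSO)prop-1-en-2-yl]-5-methyl-9-[(triethylsilyloxy)methyl]cyclodeca-4,8-dien-1-one (8Z by CIP = ring-trans C1=C10) | C/C1=C/[C@@H](O[Si](C)(C)C(C)(C)C)[C@H](C(=C)CO[Si](C)(C)C(C)(C)C)C(=O)C/C(CO[Si](CC)(CC)CC)=C/CC1 | intermediate
30 | (8R)-alcohol from 29 (8β-OH) | C/C1=C/[C@@H](O[Si](C)(C)C(C)(C)C)[C@H](C(=C)CO[Si](C)(C)C(C)(C)C)[C@H](O)C/C(CO[Si](CC)(CC)CC)=C/CC1 | intermediate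
31 | mixed anhydride of 9 with 2,4,6-trichlorobenzoic acid | O=C(OC(=O)c1c(Cl)cc(Cl)cc1Cl)[C@]1(C)O[C@@H]1C | intermediate
32 | 8β-[(2R,3R)-2,3-epoxy-2-methylbutanoate] of 30 | C/C1=C/[C@@H](O[Si](C)(C)C(C)(C)C)[C@H](C(=C)CO[Si](C)(C)C(C)(C)C)[C@H](OC(=O)[C@]2(C)O[C@@H]2C)C/C(CO[Si](CC)(CC)CC)=C/CC1 | intermediate
33 | C14 allylic alcohol (TES removed) | C/C1=C/[C@@H](O[Si](C)(C)C(C)(C)C)[C@H](C(=C)CO[Si](C)(C)C(C)(C)C)[C@H](OC(=O)[C@]2(C)O[C@@H]2C)C/C(CO)=C/CC1 | intermediate
34 | (1R,10S)-1,10-epoxy-14-ol | C/C1=C/[C@@H](O[Si](C)(C)C(C)(C)C)[C@H](C(=C)CO[Si](C)(C)C(C)(C)C)[C@H](OC(=O)[C@]2(C)O[C@@H]2C)C[C@@]2(CO)O[C@@H]2CC1 | intermediate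
35 | C14 acetate of 34 | C/C1=C/[C@@H](O[Si](C)(C)C(C)(C)C)[C@H](C(=C)CO[Si](C)(C)C(C)(C)C)[C@H](OC(=O)[C@]2(C)O[C@@H]2C)C[C@@]2(COC(C)=O)O[C@@H]2CC1 | intermediate
36 | C6,C12-diol | C/C1=C/[C@@H](O)[C@H](C(=C)CO)[C@H](OC(=O)[C@]2(C)O[C@@H]2C)C[C@@]2(COC(C)=O)O[C@@H]2CC1 | intermediate
37 | α-methylene lactol (C12 hemiacetal, both anomers) | C=C1C(O)O[C@@H]2/C=C(/C)CC[C@H]3O[C@]3(COC(C)=O)C[C@@H](OC(=O)[C@]3(C)O[C@@H]3C)[C@@H]12 | intermediate
38 | CNP0232260.3 | C=C1C(=O)O[C@@H]2/C=C(/C)CC[C@H]3O[C@]3(COC(C)=O)C[C@@H](OC(=O)[C@]3(C)O[C@@H]3C)[C@@H]12 | target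

## Step count and risks

Total steps: 22. Longest linear sequence: 17 (steps 6 to 22). Steps 1–2 and 3–5 are side branches.

Steps most likely to fail:

1. **Step 14.**
 - Risk: after the Michael addition, silyl transfer may outrun closure of the four-membered ring and leave an open-chain adduct. Addition to the β-substituted ynoate may be sluggish. The strong acid may strip allylic silyl ethers.
 - Fallback (acid-free, enamine as the nucleophile): cyclooctenone 23 is condensed with pyrrolidine (Ti(OiPr)4, toluene) to the less substituted C8=C1 pyrrolidine enamine F1. Heated with ynoate 4 in toluene, F1 should add in the classical enamine–acetylenic ester manner to the aminocyclobutene F2. F2 opens conrotatorily (amino group outward) to the ten-membered dienamine ester F3. Buffered aqueous acetic acid hydrolyses F3 to the β-keto allyl ester F4, and Pd(PPh3)4/morpholine removes the allyl carboxylate to rejoin the route at ketone 29.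

2. **Step 12.**
 - Risk: intermolecular metathesis of the vinyl group (oligomerisation) may outrun closure of the strained eight-membered ring onto a 1,1-disubstituted alkene, and ruthenium hydrides may shift alkenes.
 - Fallback (close an easier ring, then enlarge it by one carbon): Weinreb amide 19 is treated with 3-methylbut-3-enylmagnesium bromide F5 (from commercial 4-bromo-2-methylbut-1-ene and Mg) to give the lower homologue ketone F6. Metathesis of F6 closes the far less strained cycloheptenone F7. Homologation with Me3SiCHN2/AlMe3 (Tiffeneau–Demjanov type, the unbranched CH2 migrates) inserts C1 as the α-silyl cyclooctenone F8, and protodesilylation on moist silica gel rejoins the route at 23.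

3. **Step 16.**
 - Risk: poor facial selectivity, because the conformational bias of the ten-membered ring may override the oxazaborolidine.
 - Fallback (set C8 by substitution instead of by carbonyl face selection): ketone 29 is reduced with LiBH(sBu)3 under substrate control to the 8-epi alcohol F9. A Mitsunobu esterification (PPh3, diisopropyl azodicarboxylate) with acid 9 inverts C8 and rejoins the route at ester 32.

## Further compounds

F1 | step 14 | C8=C1 pyrrolidine enamine of 23 | C/C1=C/[C@@H](O[Si](C)(C)C(C)(C)C)[C@H](C(=C)CO[Si](C)(C)C(C)(C)C)/C(N2CCCC2)=C\CC1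
F2 | step 14 | cis-fused aminocyclobutene (one cis-fused diastereomer drawn) | C/C1=C/[C@@H](O[Si](C)(C)C(C)(C)C)[C@H](C(=C)CO[Si](C)(C)C(C)(C)C)[C@@]2(N3CCCC3)C(C(=O)OCC=C)=C(CO[Si](CC)(CC)CC)[C@H]2CC1
F3 | step 14 | ten-membered dienamine ester | C/C1=C/[C@@H](O[Si](C)(C)C(C)(C)C)[C@H](C(=C)CO[Si](C)(C)C(C)(C)C)/C(N2CCCC2)=C(C(=O)OCC=C)\C(CO[Si](CC)(CC)CC)=C\CC1
F4 | step 14 | β-keto allyl ester (epimers at C9) | C/C1=C/[C@@H](O[Si](C)(C)C(C)(C)C)[C@H](C(=C)CO[Si](C)(C)C(C)(C)C)C(=O)C(C(=O)OCC=C)/C(CO[Si](CC)(CC)CC)=C/CC1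
F5 | step 12 | 3-methylbut-3-enylmagnesium bromide | C=C(C)CC[Mg]Br
F6 | step 12 | lower homologue ketone | C=C[C@@H](O[Si](C)(C)C(C)(C)C)[C@H](C(=C)CO[Si](C)(C)C(C)(C)C)C(=O)CCC(C)=C
F7 | step 12 | cycloheptenone | C/C1=C/[C@@H](O[Si](C)(C)C(C)(C)C)[C@H](C(=C)CO[Si](C)(C)C(C)(C)C)C(=O)CC1
F8 | step 12 | α-silyl cyclooctenone (epimers at C1) | C/C1=C/[C@@H](O[Si](C)(C)C(C)(C)C)[C@H](C(=C)CO[Si](C)(C)C(C)(C)C)C(=O)C([Si](C)(C)C)CC1
F9 | step 16 | 8-epi alcohol | C/C1=C/[C@@H](O[Si](C)(C)C(C)(C)C)[C@H](C(=C)CO[Si](C)(C)C(C)(C)C)[C@@H](O)C/C(CO[Si](CC)(CC)CC)=C/CC1
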